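A dead catalyst cannot turn over, and a substrate molecule that has gone to side product cannot become target, so I asked what chance one substrate molecule had of reaching target first.

    free catalyst → spent catalyst A (k1 = 0.329 h⁻¹, Ea1 = 92.0 kJ mol⁻¹)
    substrate + free catalyst → free catalyst + target (k2 = 527 M⁻¹ h⁻¹, Ea2 = 67.0 kJ mol⁻¹)
    free catalyst + added ligand ⇌ idle complex (K3 = 421 M⁻¹, k3 = 6260 M⁻¹ h⁻¹, Ea3 = 40.0 kJ mol⁻¹, ΔH3 = −55.0 kJ mol⁻¹)
    substrate → side product (k4 = 0.142 h⁻¹, Ea4 = 111 kJ mol⁻¹)
    free catalyst + target → spent catalyst B (k5 = 0.242 M⁻¹ h⁻¹, Ea5 = 61.0 kJ mol⁻¹)
    (constants at 35 °C)

in all of them: substrate 0.50 M; free catalyst 0.25 mM; added ligand 0.59 mM; time 40 h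

| charge | remark | temperature |
|---|---|---|
| alder | at 60 °C until 20 h, from then on at 35 °C |  |
| larch |  | 60 °C |
| oak |  | 35 °C |

- the list of constants is for 35 °C, to be carried to other temperatures by the activation energies and enthalpies

* the flask that comes out highest in amount of target, in percent of the substrate charged, or "all alike" when all lie within 1.5 percentage points (alder / larch / oak / all alike)
* target at the end, in percent of the substrate charged, alder
* target at the end, in percent of the substrate charged, larch
* target at the end, in percent of the substrate charged, oak

I followed one substrate molecule through a race. Turnover takes it at a pseudo-first-order rate, the turnover constant times [free catalyst]. The side step takes it at its own constant, while the catalyst dies. The added ligand keeps part of the catalyst as idle complex, which slows turnover and death alike by a shelter factor, one plus the binding constant times [added ligand]. I treated catalyst death as a single clock and let the first event end the race: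

odds of target = turnover constant × [free catalyst as charged] / (death constant + side constant × shelter factor)

chance of target = odds / (one + odds)

Before using it, I asked what had to be known well in oak. The substrate charge does not appear in it. Time does not stand in it either, which I accepted for oak because the mean catalyst lifetime of 3.79 h is shorter than 40 h. With a quarter of the substrate as target in oak, target kills catalyst at 0.0302 h⁻¹, less than the death constant 0.329 h⁻¹, so I left that step out. In the formula for oak, twice the ligand took off 1.1 percentage points. Twice the side constant took off 4.5 points, and twice the death constant 7 points. Twice the catalyst charge added 14 points.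

Now the numbers. For oak, I reckoned turnover with the whole charge free at 0.132 h⁻¹ and the shelter factor at 1.25, which gave 0.260, the odds of target, turnover set against both losing paths together. That meant 20.6 % for oak.

At 60 °C, I carried death to 4.87 h⁻¹, the side step to 3.67 h⁻¹ and turnover with the whole charge free to 0.938 h⁻¹, with shelter 1.05. The odds for larch came to 0.108, so I put larch at 9.71 %. Because the hot catalyst lifetime of 0.216 h is far shorter than 20 h, I gave alder the same reckoning, 9.71 %. My pick was oak.

The forecast also named oak, with 10 % for alder, 10 % for larch and 22 % for oak, the last above mine. Its grounds for the oak stall: “the catalyst dies within hours and the ligand only briefly shelters it”.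

The simulation put oak first, with 21.9 %, against 10.0 % for alder and 10.0 % for larch. In alder, the side step used substrate 3.9 times as fast as turnover at the start and 9.4 times as fast at 0.176 h. By 40.0 h, side product in alder stood at 90.0 %. Read as odds, oak's result is 0.280, beside my 0.260, and at 400 h oak held 21.9 %.

A neighbour of alder was charged with 0.0630 mM of free catalyst. The catalyst charge stands in the numerator of the odds, so they scale to 0.0271, a chance of 2.64 %. The simulation gave that neighbour 2.66 %.

The constants were chosen freely; what happens was integrated by code.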